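Assumption: cembrane numbering is used. C1 is the ring carbon bearing the acrylic acid, C3 bears OAc, and the methyl carbinols are C4, C8 and C12. The target is 1R,3R,4S,7S,8R,11S,12R.

## Retrosynthetic overview
1. Three building blocks are used: (R)-carvone **1** (C1–C4, C13–C17, 4-Me), bromide **2** (C5–C8) and L-glutamic-acid-derived lactone acid **3** (C9–C12). The 12-Me and 8-Me groups come from Me2CuLi and AlMe3.
2. Endgame: the isopropenyl group is oxidised to the acrylic acid (SeO2, then Pinnick) after diol-selective C3 acetylation of the bridged tetraol.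
3. The oxolane is the second ring formed. C11-OH adds transannularly (5-exo-dig) to a C7≡C8 cycloalkyne. Enol-ether epoxidation and AlMe3 opening then set C7 and C8.
4. The 14-membered carbocycle is the first ring formed. The C8–C9 bond is made by a visible-light Ni/photoredox decarboxylative C(sp3)–C(sp) macrocyclisation.
5. The chain is assembled through C12–C13 (organocerium plus (S)-solerone) and C4–C5 (Grignard plus α-silyloxy ketone), both under Felkin/Cornforth control. The western keto-aldehyde comes from cleaving the ring alkene of cis-carveol.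

## Route

**Step 1**
Reactants: **1** (R)-(−)-carvone
Product: **4** (−)-cis-carveol, (1R,5R)-2-methyl-5-(prop-1-en-2-yl)cyclohex-2-en-1-ol
Conditions: NaBH4, CeCl3·7H2O, MeOH, 0 °C
Reagents that add atoms: none
Why: Luche 1,2-reduction delivers hydride axially, giving the alcohol cis to the isopropenyl group (≥95:5), so C3 (R) is set from the bought C1.

**Step 2**
Reactants: **4** cis-carveol
Product: **5** (1R,2R,4S,6S)-1-methyl-4-(prop-1-en-2-yl)-7-oxabicyclo[4.1.0]heptan-2-ol (epoxide syn to OH)
Conditions: VO(acac)2 (1 mol %), t-BuOOH, PhMe, 0 °C → rt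
Reagents that add atoms: tert-butyl hydroperoxide, CC(C)(C)OO
Why: Hydroxyl-directed vanadium epoxidation touches only the allylic ring alkene and leaves the isopropenyl group intact; the two new centres are destroyed in Step 4.

**Step 3**
Reactants: **5** epoxy alcohol
Product: **6** TBS ether of **5**
Conditions: TBSCl, imidazole, DMAP, DMF, rt
Reagents that add atoms: TBSCl, CC(C)(C)[Si](C)(C)Cl
Why: Silylation blocks C3–C4 glycol cleavage in Step 4 and provides the bulky non-chelating α-oxygen needed in Step 7.

**Step 4**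
Reactants: **6** silyl epoxide
Product: **7** (3S,5R)-5-(TBSO)-6-oxo-3-(prop-1-en-2-yl)heptanal (C4 methyl ketone, C13 aldehyde)
Conditions: H5IO6, THF/H2O, 0 °C → rt
Reagents that add atoms: water, O
Why: One-pot epoxide hydrolysis and Malaprade cleavage (as used on limonene oxide) opens the ring without touching C1, C3 or the 1,1-disubstituted alkene.

**Step 5**
Reactants: **7** keto aldehyde
Product: **8** (3R,5R)-3-(TBSO)-7-hydroxy-5-(prop-1-en-2-yl)heptan-2-one
Conditions: NaBH4 (0.3 equiv), CH2Cl2/EtOH, −78 °C
Reagents that add atoms: none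
Why: Low-temperature borohydride reduction is chemoselective for the aldehyde over the hindered ketone.

**Step 6**
Reactants: **8** hydroxy ketone
Product: **9** (3R,5S)-3-(TBSO)-7-iodo-5-(prop-1-en-2-yl)heptan-2-one
Conditions: I2, PPh3, imidazole, CH2Cl2, 0 °C
Reagents that add atoms: iodine, II
Why: Appel iodination of the only free (primary) alcohol.

**Step 7**
Reactants: **9** iodo ketone; **2** 4-bromo-1-(trimethylsilyl)but-1-yne
Product: **10** [(5S,6R,8S)-6-(TBSO)-5-(TESO)-10-iodo-5-methyl-8-(prop-1-en-2-yl)dec-1-yn-1-yl]trimethylsilane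
Conditions: **2**, Mg, THF; add to **9**, Et2O, −78 °C; then TESOTf, 2,6-lutidine, −78 → 0 °C (one pot)
Reagents that add atoms: TESOTf, CC[Si](CC)(CC)OS(=O)(=O)C(F)(F)F
Why: Polar Felkin–Anh Grignard addition to the α-OTBS methyl ketone (attack anti to C–O) gives the anti C3/C4 relationship, i.e. 4S; the primary iodide is inert at −78 °C and the alkoxide is capped in situ.

**Step 8**
Reactants: **3** (S)-5-oxotetrahydrofuran-2-carboxylic acid
Product: **11** (S)-5-acetyldihydrofuran-2(3H)-one ((S)-solerone)
Conditions: (COCl)2, cat. DMF, CH2Cl2; concentrate; Me2CuLi, Et2O, −78 °C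
Reagents that add atoms: lithium dimethylcuprate, [Li+].C[Cu-]C
Why: Gilman ketone synthesis from the acid chloride stops at the methyl ketone, spares the lactone and does not touch the bought C11 centre.

**Step 9**
Reactants: **10** iodide; **11** (S)-solerone
Product: **12** seco-lactone (1R,3R,4S,11S,12R), with the C12–C13 bond formed, C12-OTES, and C11-O held in the γ-lactone
Conditions: t-BuLi (2.1 equiv), Et2O/pentane, −78 °C; CeCl3·2LiCl, THF; **11**, −78 °C; then TESOTf, 2,6-lutidine, → 0 °C
Reagents that add atoms: TESOTf, CC[Si](CC)(CC)OS(=O)(=O)C(F)(F)F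
Why: After I/Li exchange, the non-basic organocerium adds to the ketone in preference to the lactone. The poorly basic acyloxy oxygen enforces the Cornforth/Felkin mode (attack past H), giving the anti C11/C12 pair, i.e. 12R.

**Step 10**
Reactants: **12** TMS-alkyne
Product: **13** 1-bromoalkyne (C8–Br), otherwise as **12**
Conditions: NBS, AgNO3 (10 mol %), acetone, rt, dark
Reagents that add atoms: N-bromosuccinimide, BrN1C(=O)CCC1=O
Why: Silver-catalysed bromodesilylation of an alkynylsilane; silyl ethers, the lactone and the alkene are tolerated.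

**Step 11 (key step)**
Reactants: **13** bromoalkyne lactone
Product: **14** (1R,3R,4S,11S,12R)-3-(TBSO)-4,12-bis(TESO)-11-hydroxy-4,12-dimethyl-1-(prop-1-en-2-yl)cyclotetradec-7-yne
Conditions: CsOH·H2O (1.0 equiv), THF/H2O, 0 °C, azeotropic drying; then 4CzIPN (2 mol %), NiCl2·glyme (10 mol %), dtbbpy (12 mol %), DMF/MeCN (1 mM), 450 nm LEDs, 25 °C, Ar
Reagents that add atoms: none
Why: Proposed new method: a visible-light Ni/photoredox decarboxylative C(sp3)–C(sp) macrocyclisation in which Ni(0) inserts into C8–Br to give a tethered alkynyl–Ni(II), excited 4CzIPN oxidises the unprotected γ-hydroxy carboxylate (loss of CO2) to the primary C9 radical, that radical is captured intramolecularly by the Ni(II) centre, Ni(III) reductively eliminates the C8–C9 bond, and 4CzIPN•− returns Ni(I) to Ni(0), so the cycle is redox-neutral and the low radical concentration at 1 mM favours the strain-free 14-membered cycloalkyne over dimers; the closest known reaction types are metallaphotoredox decarboxylative vinylation/arylation of carboxylic acids, Ni-catalysed reductive decarboxylative alkynylation of redox-active esters with bromoalkynes, and photoredox decarboxylative macrocyclisation, and no stereocentre is touched.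

**Step 12**
Reactants: **14** cycloalkynol
Product: **15** bridged (7Z)-enol ether (8,11-epoxy, C7=C8; O cis to C6)
Conditions: (JohnPhos)Au(MeCN)SbF6 (2 mol %), 4 Å MS, CH2Cl2, 0 °C; Et3N quench
Reagents that add atoms: none
Why: Transannular 5-exo-dig hydroalkoxylation (anti-oxyauration then protodeauration) gives the Z-enol ether; O4 and O12 are silylated, so only O11 can add.

**Step 13**
Reactants: **15** enol ether
Product: **16** (1R,3R,4S,7S,8R,11S,12R)-8,11-epoxy-7-ol carrying 8-Me (C3-OTBS, C4/C12-OTES)
Conditions: DMDO, CH2Cl2, −78 °C; remove volatiles; AlMe3 (5 equiv), CH2Cl2, −78 → −20 °C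
Reagents that add atoms: dimethyldioxirane, CC1(C)OO1; trimethylaluminium, C[Al](C)C
Why: In this glycal-type epoxidation/C-ketoside formation, DMDO attacks the electron-rich enol ether (not the isopropenyl group) on the outer face anti to C12. Al-bound methyl is then delivered to the C8 oxocarbenium on the same face (syn opening). This gives the cis-2,5-oxolane with 8R, and the Z geometry fixes 7S.

**Step 14**
Reactants: **16**
Product: **17** tetraol (3,4,7,12-OH), (1R,3R,4S,7S,8R,11S,12R)
Conditions: TBAF, THF, 40 °C
Reagents that add atoms: none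
Why: Global fluoride desilylation; no base-sensitive group is present yet.

**Step 15**
Reactants: **17** tetraol
Product: **18** 3-O-acetate
Conditions: Bu2SnO, MeOH, reflux; evaporate; AcCl (1.05 equiv), CH2Cl2, 0 °C
Reagents that add atoms: acetyl chloride, CC(Cl)=O
Why: Stannylene-acetal monoacylation works because only C3/C4 is a free 1,2-diol; it is activated and acylated at its secondary oxygen, leaving the isolated C7-OH and the tertiary alcohols free.

**Step 16**
Reactants: **18**
Product: **19** enal (C15(=CH2)–CHO)
Conditions: SeO2 (1.5 equiv), 1,4-dioxane, 60 °C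
Reagents that add atoms: selenium dioxide, O=[Se]=O
Why: Riley allylic oxidation (ene, then [2,3]-shift) acts on the only remaining alkene and converts the isopropenyl methyl to the aldehyde.

**Step 17**
Reactants: **19** enal
Product: **20** target
Conditions: NaClO2, NaH2PO4, 2-methyl-2-butene, t-BuOH/H2O, rt
Reagents that add atoms: sodium chlorite, [Na+].[O-]Cl=O
Why: Pinnick oxidation converts the enal to the acrylic acid without affecting the alcohols, acetate or oxolane.

## Compound list

| No. | Name | SMILES | Role |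
|---|---|---|---|
| 1 | (R)-carvone | `CC1=CC[C@H](CC1=O)C(C)=C` | starting material |
| 2 | 4-bromo-1-(trimethylsilyl)but-1-yne | `BrCCC#C[Si](C)(C)C` | starting material |
| 3 | (S)-5-oxotetrahydrofuran-2-carboxylic acid | `OC(=O)[C@@H]1CCC(=O)O1` | starting material |
| 4 | (−)-cis-carveol | `CC1=CC[C@H](C[C@H]1O)C(C)=C` | intermediate |
| 5 | syn-epoxy alcohol | `C[C@]12O[C@H]1C[C@@H](C(C)=C)C[C@H]2O` | intermediate |
| 6 | TBS ether of 5 | `C[C@]12O[C@H]1C[C@@H](C(C)=C)C[C@H]2O[Si](C)(C)C(C)(C)C` | intermediate |
| 7 | keto aldehyde | `CC(=O)[C@H](O[Si](C)(C)C(C)(C)C)C[C@@H](CC=O)C(C)=C` | intermediate |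
| 8 | hydroxy ketone | `CC(=O)[C@H](O[Si](C)(C)C(C)(C)C)C[C@@H](CCO)C(C)=C` | intermediate |
| 9 | iodo ketone | `CC(=O)[C@H](O[Si](C)(C)C(C)(C)C)C[C@@H](CCI)C(C)=C` | intermediate |
| 10 | western iodide | `C=C(C)[C@H](CCI)C[C@@H](O[Si](C)(C)C(C)(C)C)[C@@](C)(O[Si](CC)(CC)CC)CCC#C[Si](C)(C)C` | intermediate |
| 11 | (S)-solerone | `CC(=O)[C@@H]1CCC(=O)O1` | intermediate |
| 12 | seco-lactone (TMS-alkyne) | `C=C(C)[C@H](CC[C@@](C)(O[Si](CC)(CC)CC)[C@@H]1CCC(=O)O1)C[C@@H](O[Si](C)(C)C(C)(C)C)[C@@](C)(O[Si](CC)(CC)CC)CCC#C[Si](C)(C)C` | intermediate |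
| 13 | seco-lactone (bromoalkyne) | `C=C(C)[C@H](CC[C@@](C)(O[Si](CC)(CC)CC)[C@@H]1CCC(=O)O1)C[C@@H](O[Si](C)(C)C(C)(C)C)[C@@](C)(O[Si](CC)(CC)CC)CCC#CBr` | intermediate |
| 14 | cyclotetradec-7-yn-11-ol | `C=C(C)[C@@H]1CC[C@@](C)(O[Si](CC)(CC)CC)[C@@H](O)CCC#CCC[C@](C)(O[Si](CC)(CC)CC)[C@H](O[Si](C)(C)C(C)(C)C)C1` | intermediate |
| 15 | bridged Z-enol ether | `C=C(C)[C@@H]1CC[C@@](C)(O[Si](CC)(CC)CC)[C@@H]2CC/C(O2)=C/CC[C@](C)(O[Si](CC)(CC)CC)[C@H](O[Si](C)(C)C(C)(C)C)C1` | intermediate |
| 16 | oxolane 7-ol, trisilyl | `C=C(C)[C@@H]1CC[C@@](C)(O[Si](CC)(CC)CC)[C@@H]2CC[C@@](C)(O2)[C@@H](O)CC[C@](C)(O[Si](CC)(CC)CC)[C@H](O[Si](C)(C)C(C)(C)C)C1` | intermediate |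
| 17 | tetraol | `C=C(C)[C@@H]1CC[C@@](C)(O)[C@@H]2CC[C@@](C)(O2)[C@@H](O)CC[C@](C)(O)[C@H](O)C1` | intermediate |
| 18 | 3-acetate | `C=C(C)[C@@H]1CC[C@@](C)(O)[C@@H]2CC[C@@](C)(O2)[C@@H](O)CC[C@](C)(O)[C@H](OC(C)=O)C1` | intermediate |
| 19 | enal | `C=C(C=O)[C@@H]1CC[C@@](C)(O)[C@@H]2CC[C@@](C)(O2)[C@@H](O)CC[C@](C)(O)[C@H](OC(C)=O)C1` | intermediate |
| 20 | target | `C=C(C(=O)O)[C@@H]1CC[C@@](C)(O)[C@@H]2CC[C@@](C)(O2)[C@@H](O)CC[C@](C)(O)[C@H](OC(C)=O)C1` | target |

## Step count
- Total steps: 17.
- Longest linear sequence: 16 (Steps 1–7 and 9–17).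

## Steps most likely to fail
1. **Step 11 (proposed macrocyclisation).** Possible failures are slow oxidation of the primary carboxylate, diyne formation, or hydrodecarboxylation.
   - Fallback (known chemistry): ring-closing alkyne metathesis.
   - Use the Grignard from 5-bromopent-2-yne in Step 7.
   - After Step 9, reduce the lactone to the lactol (DIBAL-H) and convert it to a methyl-capped alkyne (Ohira–Bestmann, then MeI), so the lactone carbonyl carbon becomes C8.
   - Close C7≡C8 with a Mo alkylidyne/silanolate catalyst to reach **14**.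
2. **Step 9 (organocerium addition to the keto-lactone).** Possible failures are attack on the lactone, enolisation, or modest dr.
   - Fallback: switch the stereochemical model from Cornforth to Cram-chelate.
   - Couple iodide **10** with the acid chloride of **3** by Ni/Mn reductive acylation to give the C12 ketone.
   - After the oxolane is in place, add MeMgBr under chelation by the ring oxygen. Reversing the order of substituent introduction under the reversed model gives the same 12R.
3. **Step 13 (epoxidation and syn-methyl delivery).** Possible failures are the wrong face, anti opening, or hydride/elimination side paths.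
   - Fallback: abandon the alkyne/enol-ether logic.
   - Close the ring onto a (7Z)-C7=C8(Me) olefin by B-alkyl Suzuki coupling of a (Z)-vinyl iodide.
   - Carry out an Os(VI)-catalysed oxidative cyclisation of the free 11,12-diol. This is a stereospecific syn addition that gives only the cis-oxolane, and it delivers the same 7S,8R.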